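**Plan**

- Retrosynthetic cuts: the side chain at C13–C14 (Stille coupling), C12=C13 (iodo-ylide Wittig) and C11–C12 (Wittig homologation); the C6 and C7 oxygens back to a C6=C7 alkene; then C5–C10 and C8–C9 together, which opens rings A and B to an acyclic trienoyl imide; the chain is cut at C1–C10, C5=C6 and C3–C4.
- Enabling feature: C5–C10 and C8–C9 are the two bonds of ring B that link the stereocentres C5, C10 (quaternary), C9 and C8 (tertiary carbinol). With C5–C8 as a 1-silyloxydiene and C9=C10 as a 3-methyl enoyl dienophile joined through C1–C4, one [4+2] forms both bonds.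
- Forward order: chain assembly (nitrile alkylation, Julia–Kocienski olefination, carbocupration), imide and silyl dienol ether formation, rings A and B together in one step, then ring B oxygenation, with the diene completed last.
- Stereochemistry: C5, C8, C9 and C10 come from the cycloaddition (relative configuration from the three alkene geometries, absolute from a chiral copper bis(oxazoline) catalyst). C6 comes from dihydroxylation anti to C20, C7 from oxidation and axial hydride delivery, and the (12Z) alkene from the iodo-ylide olefination and a stereoretentive coupling.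

Key step: step 11

Remark: carbons carry labdane numbers (C17 on C8, C20 on C10, side chain C11–C16) and bicyclic compounds are named with C9 as position 1 of the naphthalene skeleton; the sense of induction in step 11 is assumed to follow the square-planar chelate model of the copper catalyst, the (R,R)-ligand being the remedy if the opposite sense arises.

**Route**

Step 1
Reactants: 1 isobutyronitrile; 2 1-bromo-3-chloropropane
Product: 4 5-chloro-2,2-dimethylpentanenitrile, via lithiated isobutyronitrile 3 (not isolated)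
Conditions: LiN(iPr)2, THF, −78 °C; then 2, −78 → 25 °C
Reagents that add atoms: none
Why: SN2 alkylation of the lithiated nitrile is selective for bromide over chloride and builds the C4 quaternary carbon while keeping the C1 chloride for later metalation.

Step 2
Reactants: 4 5-chloro-2,2-dimethylpentanenitrile
Product: 6 5-chloro-2,2-dimethylpentanal, via N-aluminio aldimine 5 (not isolated)
Conditions: iBu2AlH, toluene, −78 → 0 °C; then 1 M aq HCl, 0 °C
Reagents that add atoms: water, O
Why: Partial hydride reduction of the hindered nitrile stops at the aluminium imine, which hydrolyses on acidic work-up to the C5 aldehyde.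

Step 3
Reactants: 7 2-(2-bromoethyl)-2-methyl-1,3-dioxolane; 8 1-phenyl-1H-tetrazole-5-thiol
Product: 9 5-{[2-(2-methyl-1,3-dioxolan-2-yl)ethyl]sulfanyl}-1-phenyl-1H-tetrazole
Conditions: K2CO3, DMF, 25 °C
Reagents that add atoms: none
Why: SN2 S-alkylation of the acidic thiol by the primary bromide under carbonate base leaves the ketal untouched.

Step 4
Reactants: 9 tetrazolyl sulfide
Product: 10 5-{[2-(2-methyl-1,3-dioxolan-2-yl)ethyl]sulfonyl}-1-phenyl-1H-tetrazole
Conditions: 30% aq H2O2, (NH4)6Mo7O24·4H2O (cat.), EtOH, 0 → 25 °C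
Reagents that add atoms: hydrogen peroxide, OO
Why: Molybdate-catalysed peroxide oxidation of the sulfide to the sulfone is the standard entry to Julia–Kocienski reagents and tolerates the dioxolane.

Step 5
Reactants: 10 tetrazolyl sulfone; 6 5-chloro-2,2-dimethylpentanal
Product: 12 2-[(2E)-7-chloro-4,4-dimethylhept-2-en-1-yl]-2-methyl-1,3-dioxolane, via potassium sulfonyl carbanion 11 (not isolated)
Conditions: KN(SiMe3)2, DME, −60 °C; then 6, −60 → 25 °C
Reagents that add atoms: none
Why: Julia–Kocienski olefination of a phenyltetrazolyl sulfone with an α-quaternary aldehyde under potassium counter-ion in DME should give the (E)-alkene C5=C6 through the anti adduct, Smiles rearrangement and elimination.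

Step 6
Reactants: 12 chloro alkene ketal; 13 ethyl but-2-ynoate
Product: 17 ethyl (2E,8E)-3,7,7-trimethyl-10-(2-methyl-1,3-dioxolan-2-yl)deca-2,8-dienoate, via Grignard reagent 14 (not isolated), via alkylcopper reagent 15 (not isolated), via alkenylcopper adduct 16 (not isolated)
Conditions: Mg, THF, 60 °C; CuBr·SMe2, −40 °C; 13, −78 °C; sat. aq NH4Cl, −78 °C
Reagents that add atoms: none
Why: Syn carbocupration of the ynoate by the Grignard-derived alkylcopper reagent, with protonation at −78 °C before the alkenylcopper can isomerise, places the new chain cis to hydrogen and so gives the (E)-3-methyl enoate (C20 cis to the carbonyl group).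

Step 7
Reactants: 17 dienoate ester
Product: 18 (2E,8E)-3,7,7-trimethyl-10-(2-methyl-1,3-dioxolan-2-yl)deca-2,8-dienoic acid
Conditions: LiOH·H2O, THF/MeOH/H2O, 50 °C; then 1 M aq HCl to pH 4, 0 °C
Reagents that add atoms: lithium hydroxide monohydrate, [Li+].[OH-].O
Why: Saponification of the β,β-disubstituted enoate with hydroxide leaves the ketal intact, and acidification only to pH 4 in the cold avoids ketal loss.

Step 8
Reactants: 18 dienoic acid; 19 oxazolidin-2-one
Product: 21 3-[(2E,8E)-3,7,7-trimethyl-10-(2-methyl-1,3-dioxolan-2-yl)deca-2,8-dienoyl]-1,3-oxazolidin-2-one, via mixed pivalic anhydride 20 (not isolated)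
Conditions: t-BuCOCl, Et3N, THF, −20 °C; then LiCl, 19, −20 → 25 °C
Reagents that add atoms: none
Why: N-Acylation of the oxazolidinone through the mixed anhydride with LiCl and amine base avoids strong base and therefore deconjugation or isomerisation of the 3-methyl enoyl unit.

Step 9
Reactants: 21 ketal imide
Product: 22 3-[(2E,8E)-3,7,7-trimethyl-11-oxododeca-2,8-dienoyl]-1,3-oxazolidin-2-one
Conditions: PPTS (cat.), acetone/H2O, 40 °C
Reagents that add atoms: water, O
Why: Mild acid-catalysed deketalisation frees the methyl ketone without moving the β,γ-alkene into conjugation and without touching the imide.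

Step 10
Reactants: 22 keto imide
Product: 23 3-[(2E,8E,10Z)-11-{[tert-butyl(dimethyl)silyl]oxy}-3,7,7-trimethyldodeca-2,8,10-trienoyl]-1,3-oxazolidin-2-one
Conditions: TBSOTf, Et3N, CH2Cl2, −78 → 0 °C; filtration through Et3N-deactivated silica and direct use
Reagents that add atoms: tert-butyldimethylsilyl trifluoromethanesulfonate, CC(C)(C)[Si](C)(C)OS(=O)(=O)C(F)(F)F
Why: Soft enolisation with silyl triflate and amine removes the doubly activated C7 proton rather than a methyl or imide proton, and the (10Z) enol ether is expected because the silyloxy group, not the methyl group, takes the position cis to the vinyl substituent to avoid allylic 1,3-strain.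

Step 11
Reactants: 23 silyloxytrienoyl imide
Product: 24 3-{[(1S,2S,4aR,8aR)-2-{[tert-butyl(dimethyl)silyl]oxy}-2,5,5,8a-tetramethyl-1,2,4a,5,6,7,8,8a-octahydronaphthalen-1-yl]carbonyl}-1,3-oxazolidin-2-one
Conditions: [Cu{(S,S)-2,2'-isopropylidenebis(4-tert-butyl-2-oxazoline)}](SbF6)2 (10 mol %), CH2Cl2, 25 → 40 °C
Reagents that add atoms: none
Why: Proposed new method: two-point binding of the imide to the cationic, square-planar divalent copper centre should lower the dienophile LUMO enough for a strongly asynchronous [4+2] in which C5 (δ to oxygen, largest HOMO coefficient) bonds to the β-carbon C10 ahead of C8–C9 formation, or, in the stepwise limit, a Mukaiyama–Michael addition followed at once by collapse of the copper enolate carbon C9 onto the silyloxyallyl cation at C8; the closest known reaction types are the [Cu(bis(oxazoline))](SbF6)2-catalysed intramolecular Diels–Alder reaction of 2,8,10-trienoyl oxazolidinones and copper bis(oxazoline) Mukaiyama–Michael additions of silyl enol ethers, neither shown for a β,β-disubstituted dienophile facing a fully substituted silyloxy terminus. Ring A closes through the four-carbon tether as a 6-exo-trig attack of C5 on C10, and ring B closes as the cyclohexene of the [4+2] itself (a 6-exo-trig attack of C9 on C8 in the stepwise limit). C9 and C10 follow from the (2E) alkene (acyl group and C20 stay cis), C5 from the acyl-endo, tether-exo transition state that leads to the trans ring fusion, and C8 from the (10Z) enol ether, whose silyloxy group sits inside the s-cis diene and ends cis to H5 with C17 axial. The absolute configuration comes from the (S,S)-ligand, whose tert-butyl group should cover the Si face of C9 in the s-cis chelate so that C8 adds to the Re face. The step needs endo over exo selectivity, one enantioface and ring closure in preference to release of an open Michael adduct; the rigid chelate, the gem-dimethyl group on the tether and the proximity of enolate and cation in the folded intermediate should secure these, with warming to 40 °C allowed because both new bonds join congested carbons.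

Step 12
Reactants: 24 cycloadduct imide
Product: 25 [(1R,2S,4aR,8aR)-2-{[tert-butyl(dimethyl)silyl]oxy}-2,5,5,8a-tetramethyl-1,2,4a,5,6,7,8,8a-octahydronaphthalen-1-yl]methanol
Conditions: LiBH4, MeOH (1 equiv), THF, 0 → 25 °C
Reagents that add atoms: none
Why: Reductive cleavage of the N-acyl oxazolidinone by borohydride at the exocyclic carbonyl gives the C11 primary alcohol without touching the tertiary silyl ether, the alkene or any stereocentre.

Step 13
Reactants: 25 C11 alcohol
Product: 26 (1S,2S,4aR,8aR)-2-{[tert-butyl(dimethyl)silyl]oxy}-2,5,5,8a-tetramethyl-1,2,4a,5,6,7,8,8a-octahydronaphthalene-1-carbaldehyde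
Conditions: Dess–Martin periodinane, CH2Cl2, 0 → 25 °C
Reagents that add atoms: none
Why: Dess–Martin oxidation gives the hindered aldehyde under non-basic conditions, and the equatorial formyl group at C9 is the thermodynamically favoured epimer.

Step 14
Reactants: 26 C11 aldehyde
Product: 27 tert-butyl{[(1S,2S,4aR,8aR)-1-(2-methoxyethenyl)-2,5,5,8a-tetramethyl-1,2,4a,5,6,7,8,8a-octahydronaphthalen-2-yl]oxy}dimethylsilane (E/Z mixture)
Conditions: Ph3P(CH2OMe)Cl, KN(SiMe3)2, THF, 0 °C; then 26, −78 → 25 °C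
Reagents that add atoms: (methoxymethyl)triphenylphosphonium chloride, COC[P+](c1ccccc1)(c1ccccc1)c1ccccc1.[Cl-]
Why: Wittig methoxymethylenation with a small reactive ylide adds C12 to the hindered aldehyde, and the enol ether geometry is of no consequence.

Step 15
Reactants: 27 enol ether
Product: 28 [(1S,2S,4aR,8aR)-2-{[tert-butyl(dimethyl)silyl]oxy}-2,5,5,8a-tetramethyl-1,2,4a,5,6,7,8,8a-octahydronaphthalen-1-yl]acetaldehyde
Conditions: 2 M aq HCl, THF, 0 → 25 °C
Reagents that add atoms: water, O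
Why: Acid-catalysed enol ether hydrolysis (C-protonation, then hemiacetal collapse) gives the C12 aldehyde, and the tertiary TBS ether is stable to brief dilute acid.

Step 16
Reactants: 28 C12 aldehyde
Product: 29 tert-butyl({(1S,2S,4aR,8aR)-1-[(2Z)-3-iodobut-2-en-1-yl]-2,5,5,8a-tetramethyl-1,2,4a,5,6,7,8,8a-octahydronaphthalen-2-yl}oxy)dimethylsilane
Conditions: EtPPh3I, n-BuLi, THF, 25 °C; I2, −78 °C; NaN(SiMe3)2, −20 °C; then 28, −78 → −20 °C
Reagents that add atoms: ethyltriphenylphosphonium iodide, CC[P+](c1ccccc1)(c1ccccc1)c1ccccc1.[I-]; iodine, II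
Why: The Stork–Zhao-type Wittig olefination with the α-iodoethylidene ylide gives the (Z)-2-iodoalkene (iodine cis to C11) under kinetic low-temperature control, which fixes the C12=C13 geometry of the future diene.

Step 17
Reactants: 29 (Z)-iodoalkene
Product: 30 (1S,2R,3S,4S,4aR,8aR)-2-{[tert-butyl(dimethyl)silyl]oxy}-1-[(2Z)-3-iodobut-2-en-1-yl]-2,5,5,8a-tetramethyldecahydronaphthalene-3,4-diol
Conditions: OsO4 (5 mol %), N-methylmorpholine N-oxide, acetone/H2O, 25 °C
Reagents that add atoms: osmium tetroxide, O=[Os](=O)(=O)=O; N-methylmorpholine N-oxide, C[N+]1([O-])CCOCC1; water, O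
Why: Catalytic osmium tetroxide syn-dihydroxylation should take the ring alkene rather than the electron-poor iodoalkene and add anti to C20, since the other face is blocked by the axial C17, C20 and C4 methyl groups, so the C6 hydroxyl is set equatorial (final configuration) and the C7 hydroxyl axial.

Step 18
Reactants: 30 6,7-cis-diol
Product: 31 (1S,2R,3S,4S,4aR,8aR)-2-{[tert-butyl(dimethyl)silyl]oxy}-1-[(2Z)-3-iodobut-2-en-1-yl]-2,5,5,8a-tetramethyl-4-[(triethylsilyl)oxy]decahydronaphthalen-3-ol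
Conditions: Et3SiCl, imidazole, DMF, 0 °C
Reagents that add atoms: chlorotriethylsilane, CC[Si](Cl)(CC)CC
Why: Silylation is expected at the equatorial C6 hydroxyl, as usual for cis-1,2-diols on six-membered rings, because the axial C7 hydroxyl is neopentylic and flanked by the C8 silyl ether.

Step 19
Reactants: 31 C6 silyl ether
Product: 32 (1S,2R,4S,4aR,8aR)-2-{[tert-butyl(dimethyl)silyl]oxy}-1-[(2Z)-3-iodobut-2-en-1-yl]-2,5,5,8a-tetramethyl-4-[(triethylsilyl)oxy]-1,4,4a,5,6,7,8,8a-octahydronaphthalen-3(2H)-one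
Conditions: Dess–Martin periodinane, CH2Cl2, 25 °C
Reagents that add atoms: none
Why: Dess–Martin oxidation of the remaining axial secondary alcohol gives the C7 ketone without epimerising the α-silyloxy centre C6 under these non-basic conditions.

Step 20
Reactants: 32 C7 ketone
Product: 33 (1S,2R,3R,4S,4aR,8aR)-2-{[tert-butyl(dimethyl)silyl]oxy}-1-[(2Z)-3-iodobut-2-en-1-yl]-2,5,5,8a-tetramethyl-4-[(triethylsilyl)oxy]decahydronaphthalen-3-ol
Conditions: NaBH4, MeOH/THF, −20 → 0 °C
Reagents that add atoms: none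
Why: Borohydride reduction of the cyclohexanone by axial attack from the face of H5 and H9 (the equatorial trajectory is hindered by the axial C17 methyl on the neighbouring carbon) should give the equatorial C7 alcohol, trans to both neighbouring oxygens.

Step 21
Reactants: 33 C7 equatorial alcohol
Product: 34 (1S,2R,3R,4S,4aR,8aR)-2-{[tert-butyl(dimethyl)silyl]oxy}-1-[(2Z)-3-iodobut-2-en-1-yl]-2,5,5,8a-tetramethyl-4-[(triethylsilyl)oxy]decahydronaphthalen-3-yl acetate
Conditions: Ac2O, DMAP, pyridine, 25 → 40 °C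
Reagents that add atoms: acetic anhydride, CC(=O)OC(C)=O
Why: DMAP-catalysed acetylation of the only free hydroxyl group places the acetate on C7 unambiguously.

Step 22
Reactants: 34 bis-silyl acetate
Product: 35 (1S,2R,3R,4S,4aR,8aR)-2,4-dihydroxy-1-[(2Z)-3-iodobut-2-en-1-yl]-2,5,5,8a-tetramethyldecahydronaphthalen-3-yl acetate
Conditions: HF·pyridine, pyridine, THF, 0 → 40 °C
Reagents that add atoms: none
Why: Buffered fluoride desilylation removes the secondary TES and the tertiary TBS ether without acyl migration, and is placed before the acid-sensitive hydroxy diene exists.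

Step 23
Reactants: 35 iodo diol acetate
Product: 36 (1S,2R,3R,4S,4aR,8aR)-2,4-dihydroxy-2,5,5,8a-tetramethyl-1-[(2Z)-3-methylpenta-2,4-dien-1-yl]decahydronaphthalen-3-yl acetate
Conditions: tributyl(vinyl)stannane, PdCl2(MeCN)2 (5 mol %), DMF, 25 °C
Reagents that add atoms: tributyl(vinyl)stannane, C=C[Sn](CCCC)(CCCC)CCCC
Why: Stille coupling of the (Z)-alkenyl iodide with the vinylstannane proceeds with retention of alkene geometry under neutral conditions that tolerate the free hydroxyl groups and the acetate, giving the (12Z)-diene of the target.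

**Compound list**

1 | isobutyronitrile | CC(C)C#N | starting material
2 | 1-bromo-3-chloropropane | ClCCCBr | starting material
3 | lithiated isobutyronitrile (N-lithio ketenimine form) | CC(C)=C=N[Li] | intermediate (not isolated)
4 | 5-chloro-2,2-dimethylpentanenitrile | CC(C)(CCCCl)C#N | intermediate
5 | N-(diisobutylaluminio) aldimine of 5-chloro-2,2-dimethylpentanal | CC(C)C[Al](CC(C)C)N=CC(C)(C)CCCCl | intermediate (not isolated)
6 | 5-chloro-2,2-dimethylpentanal | CC(C)(CCCCl)C=O | intermediate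
7 | 2-(2-bromoethyl)-2-methyl-1,3-dioxolane | CC1(CCBr)OCCO1 | starting material
8 | 1-phenyl-1H-tetrazole-5-thiol | Sc1nnnn1-c1ccccc1 | starting material
9 | 5-{[2-(2-methyl-1,3-dioxolan-2-yl)ethyl]sulfanyl}-1-phenyl-1H-tetrazole | CC1(CCSc2nnnn2-c2ccccc2)OCCO1 | intermediate
10 | 5-{[2-(2-methyl-1,3-dioxolan-2-yl)ethyl]sulfonyl}-1-phenyl-1H-tetrazole | CC1(CCS(=O)(=O)c2nnnn2-c2ccccc2)OCCO1 | intermediate
11 | potassium salt of the α-sulfonyl carbanion of 10 | [K+].CC1(C[CH-]S(=O)(=O)c2nnnn2-c2ccccc2)OCCO1 | intermediate (not isolated)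
12 | 2-[(2E)-7-chloro-4,4-dimethylhept-2-en-1-yl]-2-methyl-1,3-dioxolane | CC1(C/C=C/C(C)(C)CCCCl)OCCO1 | intermediate
13 | ethyl but-2-ynoate | CC#CC(=O)OCC | starting material
14 | [(5E)-4,4-dimethyl-7-(2-methyl-1,3-dioxolan-2-yl)hept-5-en-1-yl]magnesium chloride | Cl[Mg]CCCC(C)(C)/C=C/CC1(C)OCCO1 | intermediate (not isolated)
15 | [(5E)-4,4-dimethyl-7-(2-methyl-1,3-dioxolan-2-yl)hept-5-en-1-yl]copper | [Cu]CCCC(C)(C)/C=C/CC1(C)OCCO1 | intermediate (not isolated)
16 | ethyl (2Z,8E)-2-cuprio-3,7,7-trimethyl-10-(2-methyl-1,3-dioxolan-2-yl)deca-2,8-dienoate (copper cis to the new chain) | CCOC(=O)/C([Cu])=C(C)/CCCC(C)(C)/C=C/CC1(C)OCCO1 | intermediate (not isolated)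
17 | ethyl (2E,8E)-3,7,7-trimethyl-10-(2-methyl-1,3-dioxolan-2-yl)deca-2,8-dienoate | CCOC(=O)/C=C(C)/CCCC(C)(C)/C=C/CC1(C)OCCO1 | intermediate
18 | (2E,8E)-3,7,7-trimethyl-10-(2-methyl-1,3-dioxolan-2-yl)deca-2,8-dienoic acid | OC(=O)/C=C(C)/CCCC(C)(C)/C=C/CC1(C)OCCO1 | intermediate
19 | oxazolidin-2-one | O=C1NCCO1 | starting material
20 | mixed anhydride of 18 with pivalic acid | CC(C)(C)C(=O)OC(=O)/C=C(C)/CCCC(C)(C)/C=C/CC1(C)OCCO1 | intermediate (not isolated)
21 | 3-[(2E,8E)-3,7,7-trimethyl-10-(2-methyl-1,3-dioxolan-2-yl)deca-2,8-dienoyl]-1,3-oxazolidin-2-one | O=C1OCCN1C(=O)/C=C(C)/CCCC(C)(C)/C=C/CC2(C)OCCO2 | intermediate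
22 | 3-[(2E,8E)-3,7,7-trimethyl-11-oxododeca-2,8-dienoyl]-1,3-oxazolidin-2-one | O=C1OCCN1C(=O)/C=C(C)/CCCC(C)(C)/C=C/CC(C)=O | intermediate
23 | 3-[(2E,8E,10Z)-11-{[tert-butyl(dimethyl)silyl]oxy}-3,7,7-trimethyldodeca-2,8,10-trienoyl]-1,3-oxazolidin-2-one (key-step precursor) | O=C1OCCN1C(=O)/C=C(C)/CCCC(C)(C)/C=C/C=C(C)\O[Si](C)(C)C(C)(C)C | intermediate
24 | 3-{[(1S,2S,4aR,8aR)-2-{[tert-butyl(dimethyl)silyl]oxy}-2,5,5,8a-tetramethyl-1,2,4a,5,6,7,8,8a-octahydronaphthalen-1-yl]carbonyl}-1,3-oxazolidin-2-one (trans-fused; C8 silyloxy cis to H5; C9 acyl cis to C20; key-step product) | O=C1OCCN1C(=O)[C@@H]2[C@@](C)(O[Si](C)(C)C(C)(C)C)C=C[C@@H]3C(C)(C)CCC[C@]32C | intermediate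
25 | [(1R,2S,4aR,8aR)-2-{[tert-butyl(dimethyl)silyl]oxy}-2,5,5,8a-tetramethyl-1,2,4a,5,6,7,8,8a-octahydronaphthalen-1-yl]methanol | OC[C@@H]1[C@@](C)(O[Si](C)(C)C(C)(C)C)C=C[C@@H]2C(C)(C)CCC[C@]21C | intermediate
26 | (1S,2S,4aR,8aR)-2-{[tert-butyl(dimethyl)silyl]oxy}-2,5,5,8a-tetramethyl-1,2,4a,5,6,7,8,8a-octahydronaphthalene-1-carbaldehyde | O=C[C@@H]1[C@@](C)(O[Si](C)(C)C(C)(C)C)C=C[C@@H]2C(C)(C)CCC[C@]21C | intermediate
27 | tert-butyl{[(1S,2S,4aR,8aR)-1-(2-methoxyethenyl)-2,5,5,8a-tetramethyl-1,2,4a,5,6,7,8,8a-octahydronaphthalen-2-yl]oxy}dimethylsilane (E/Z mixture at the enol ether) | COC=C[C@@H]1[C@@](C)(O[Si](C)(C)C(C)(C)C)C=C[C@@H]2C(C)(C)CCC[C@]21C | intermediate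
28 | [(1S,2S,4aR,8aR)-2-{[tert-butyl(dimethyl)silyl]oxy}-2,5,5,8a-tetramethyl-1,2,4a,5,6,7,8,8a-octahydronaphthalen-1-yl]acetaldehyde | O=CC[C@@H]1[C@@](C)(O[Si](C)(C)C(C)(C)C)C=C[C@@H]2C(C)(C)CCC[C@]21C | intermediate
29 | tert-butyl({(1S,2S,4aR,8aR)-1-[(2Z)-3-iodobut-2-en-1-yl]-2,5,5,8a-tetramethyl-1,2,4a,5,6,7,8,8a-octahydronaphthalen-2-yl}oxy)dimethylsilane | I/C(C)=C\C[C@@H]1[C@@](C)(O[Si](C)(C)C(C)(C)C)C=C[C@@H]2C(C)(C)CCC[C@]21C | intermediate
30 | (1S,2R,3S,4S,4aR,8aR)-2-{[tert-butyl(dimethyl)silyl]oxy}-1-[(2Z)-3-iodobut-2-en-1-yl]-2,5,5,8a-tetramethyldecahydronaphthalene-3,4-diol (C6 hydroxyl equatorial, C7 hydroxyl axial, both anti to C20) | I/C(C)=C\C[C@@H]1[C@@](C)(O[Si](C)(C)C(C)(C)C)[C@@H](O)[C@@H](O)[C@@H]2C(C)(C)CCC[C@]21C | intermediate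
31 | (1S,2R,3S,4S,4aR,8aR)-2-{[tert-butyl(dimethyl)silyl]oxy}-1-[(2Z)-3-iodobut-2-en-1-yl]-2,5,5,8a-tetramethyl-4-[(triethylsilyl)oxy]decahydronaphthalen-3-ol | I/C(C)=C\C[C@@H]1[C@@](C)(O[Si](C)(C)C(C)(C)C)[C@@H](O)[C@@H](O[Si](CC)(CC)CC)[C@@H]2C(C)(C)CCC[C@]21C | intermediate
32 | (1S,2R,4S,4aR,8aR)-2-{[tert-butyl(dimethyl)silyl]oxy}-1-[(2Z)-3-iodobut-2-en-1-yl]-2,5,5,8a-tetramethyl-4-[(triethylsilyl)oxy]-1,4,4a,5,6,7,8,8a-octahydronaphthalen-3(2H)-one | I/C(C)=C\C[C@@H]1[C@@](C)(O[Si](C)(C)C(C)(C)C)C(=O)[C@@H](O[Si](CC)(CC)CC)[C@@H]2C(C)(C)CCC[C@]21C | intermediate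
33 | (1S,2R,3R,4S,4aR,8aR)-2-{[tert-butyl(dimethyl)silyl]oxy}-1-[(2Z)-3-iodobut-2-en-1-yl]-2,5,5,8a-tetramethyl-4-[(triethylsilyl)oxy]decahydronaphthalen-3-ol (C7 hydroxyl equatorial) | I/C(C)=C\C[C@@H]1[C@@](C)(O[Si](C)(C)C(C)(C)C)[C@H](O)[C@@H](O[Si](CC)(CC)CC)[C@@H]2C(C)(C)CCC[C@]21C | intermediate
34 | (1S,2R,3R,4S,4aR,8aR)-2-{[tert-butyl(dimethyl)silyl]oxy}-1-[(2Z)-3-iodobut-2-en-1-yl]-2,5,5,8a-tetramethyl-4-[(triethylsilyl)oxy]decahydronaphthalen-3-yl acetate | I/C(C)=C\C[C@@H]1[C@@](C)(O[Si](C)(C)C(C)(C)C)[C@H](OC(C)=O)[C@@H](O[Si](CC)(CC)CC)[C@@H]2C(C)(C)CCC[C@]21C | intermediate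
35 | (1S,2R,3R,4S,4aR,8aR)-2,4-dihydroxy-1-[(2Z)-3-iodobut-2-en-1-yl]-2,5,5,8a-tetramethyldecahydronaphthalen-3-yl acetate | I/C(C)=C\C[C@@H]1[C@@](C)(O)[C@H](OC(C)=O)[C@@H](O)[C@@H]2C(C)(C)CCC[C@]21C | intermediate
36 | (1S,2R,3R,4S,4aR,8aR)-2,4-dihydroxy-2,5,5,8a-tetramethyl-1-[(2Z)-3-methylpenta-2,4-dien-1-yl]decahydronaphthalen-3-yl acetate (CNP0225877.2; labdane locants 5R,6S,7R,8R,9S,10R,12Z) | C=C/C(C)=C\C[C@@H]1[C@@](C)(O)[C@H](OC(C)=O)[C@@H](O)[C@@H]2C(C)(C)CCC[C@]21C | target

**Count and risks**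

Total step count: 23. Longest linear sequence: 21 steps (steps 1, 2 and 5 to 23, from isobutyronitrile); steps 3 and 4 prepare the sulfone on a side branch.

Steps most likely to fail:

1. Step 11. The trisubstituted dienophile may not engage under the mild copper Lewis acid, the reaction may stall after the first bond at an open-chain Michael adduct or a desilylated enone, or the catalyst may discriminate the two faces poorly. The fallback replaces catalyst control by a covalently bound chiral auxiliary and a stronger stoichiometric Lewis acid, the established auxiliary-controlled intramolecular Diels–Alder reaction of chiral trienoyl oxazolidinones. It sets out from acid 18 and returns at alcohol 25. Acid 18 is converted through its pivalic mixed anhydride (t-BuCOCl, Et3N, LiCl) with (R)-4-benzyl-1,3-oxazolidin-2-one into the benzyl ketal imide F1. Deketalisation (PPTS, aqueous acetone) gives the benzyl keto imide F2, and TBSOTf/Et3N gives the benzyl silyl dienol ether F3. Me2AlCl (1.4 equiv, CH2Cl2, −78 → −30 °C) forms the cationic aluminium chelate, in which the benzyl group should shield the Si face of C9, and gives the benzyl cycloadduct F4. LiBH4 then removes the auxiliary and delivers 25.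

2. Step 18. Site selection between the two hindered secondary hydroxyl groups may be poor, with silylation at O7 or at both oxygens. The fallback differentiates the diol through a cyclic orthoester instead of by relative rates; it sets out from diol 30 and returns at silyl ether 31. Trimethyl orthoacetate and PPTS give the cyclic orthoacetate F5. Brief treatment with aqueous acetic acid opens it by the usual rule to the axial ester, the axial C7 acetate F6 with the equatorial C6 hydroxyl free. Et3SiOTf/2,6-lutidine gives the silyl ether acetate F7, and iBu2AlH at −78 °C removes the acetate to give 31.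

3. Step 16. Enolisation of the α-unbranched aldehyde by the basic iodo-ylide and erosion of the Z geometry may leave little of the iodoalkene. The fallback builds the trisubstituted alkene by stepwise substitution of a 1,1-dihaloalkene; it sets out from aldehyde 28 and returns at iodoalkene 29. Ramirez dibromo-olefination (CBr4, PPh3) gives the dibromoalkene F8. A trans-selective Negishi methylation (Me2Zn, PdCl2[bis(2-diphenylphosphinophenyl) ether] as catalyst) replaces the bromine trans to C11 and gives the (Z)-bromoalkene F9. Copper-catalysed halogen exchange (CuI, NaI, N,N'-dimethylethylenediamine, dioxane, 110 °C), which retains alkene geometry, converts F9 into 29.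

**Further compounds**

F1 | step 11 | (4R)-4-benzyl-3-[(2E,8E)-3,7,7-trimethyl-10-(2-methyl-1,3-dioxolan-2-yl)deca-2,8-dienoyl]-1,3-oxazolidin-2-one | O=C1OC[C@@H](Cc2ccccc2)N1C(=O)/C=C(C)/CCCC(C)(C)/C=C/CC3(C)OCCO3
F2 | step 11 | (4R)-4-benzyl-3-[(2E,8E)-3,7,7-trimethyl-11-oxododeca-2,8-dienoyl]-1,3-oxazolidin-2-one | O=C1OC[C@@H](Cc2ccccc2)N1C(=O)/C=C(C)/CCCC(C)(C)/C=C/CC(C)=O
F3 | step 11 | (4R)-4-benzyl-3-[(2E,8E,10Z)-11-{[tert-butyl(dimethyl)silyl]oxy}-3,7,7-trimethyldodeca-2,8,10-trienoyl]-1,3-oxazolidin-2-one | O=C1OC[C@@H](Cc2ccccc2)N1C(=O)/C=C(C)/CCCC(C)(C)/C=C/C=C(C)\O[Si](C)(C)C(C)(C)C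
F4 | step 11 | (4R)-4-benzyl-3-{[(1S,2S,4aR,8aR)-2-{[tert-butyl(dimethyl)silyl]oxy}-2,5,5,8a-tetramethyl-1,2,4a,5,6,7,8,8a-octahydronaphthalen-1-yl]carbonyl}-1,3-oxazolidin-2-one | O=C1OC[C@@H](Cc2ccccc2)N1C(=O)[C@@H]3[C@@](C)(O[Si](C)(C)C(C)(C)C)C=C[C@@H]4C(C)(C)CCC[C@]43C
F5 | step 18 | 6,7-cyclic methyl orthoacetate of diol 30 (2-methoxy-2-methyl-1,3-dioxolane cis-fused at C6–C7, orthoester carbon as a mixture) | I/C(C)=C\C[C@@H]1[C@@](C)(O[Si](C)(C)C(C)(C)C)[C@H]2OC(C)(OC)O[C@H]2[C@@H]3C(C)(C)CCC[C@]31C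
F6 | step 18 | (1S,2R,3S,4S,4aR,8aR)-2-{[tert-butyl(dimethyl)silyl]oxy}-4-hydroxy-1-[(2Z)-3-iodobut-2-en-1-yl]-2,5,5,8a-tetramethyldecahydronaphthalen-3-yl acetate (axial acetate) | I/C(C)=C\C[C@@H]1[C@@](C)(O[Si](C)(C)C(C)(C)C)[C@@H](OC(C)=O)[C@@H](O)[C@@H]2C(C)(C)CCC[C@]21C
F7 | step 18 | (1S,2R,3S,4S,4aR,8aR)-2-{[tert-butyl(dimethyl)silyl]oxy}-1-[(2Z)-3-iodobut-2-en-1-yl]-2,5,5,8a-tetramethyl-4-[(triethylsilyl)oxy]decahydronaphthalen-3-yl acetate (axial acetate) | I/C(C)=C\C[C@@H]1[C@@](C)(O[Si](C)(C)C(C)(C)C)[C@@H](OC(C)=O)[C@@H](O[Si](CC)(CC)CC)[C@@H]2C(C)(C)CCC[C@]21C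
F8 | step 16 | tert-butyl{[(1S,2S,4aR,8aR)-1-(3,3-dibromoprop-2-en-1-yl)-2,5,5,8a-tetramethyl-1,2,4a,5,6,7,8,8a-octahydronaphthalen-2-yl]oxy}dimethylsilane | BrC(Br)=CC[C@@H]1[C@@](C)(O[Si](C)(C)C(C)(C)C)C=C[C@@H]2C(C)(C)CCC[C@]21C
F9 | step 16 | tert-butyl({(1S,2S,4aR,8aR)-1-[(2Z)-3-bromobut-2-en-1-yl]-2,5,5,8a-tetramethyl-1,2,4a,5,6,7,8,8a-octahydronaphthalen-2-yl}oxy)dimethylsilane | Br/C(C)=C\C[C@@H]1[C@@](C)(O[Si](C)(C)C(C)(C)C)C=C[C@@H]2C(C)(C)CCC[C@]21C
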